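## Retrosynthetic overview

1. The target comes from its phenol silyl ether; the 16-membered lactone ring is closed last, at the side-chain trisubstituted alkene, by stereoretentive ring-closing metathesis of an (E)-but-2-en-2-yl group with a terminal vinyl group.
2. The metathesis diene comes from a Suzuki–Miyaura allyl–aryl coupling (aryl–CH2 bond) of a cyclopentenylmethyl carbonate (fragment A) with the arylboronate of a bromobenzoate ester (fragment B).
3. Fragment A: an organocatalytic alkenylborate conjugate addition/aldol condensation cascade on (E)-6-oxohept-2-enal sets the ring stereocentre and builds the cyclopentene.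
4. Fragment B: geranyl acetate, Shi epoxidation/hydrolysis (carbinol centre), vinylation, esterification with 3-bromo-4-silyloxybenzoic acid, second Shi epoxidation (epoxide centres).
5. Ring order: cyclopentene (step 2), epoxide (step 9), macrolactone (step 11); the benzene ring is bought.

Locants used for late compounds: C1 = benzylic CH2; C2–C6 = cyclopentene (C2=C3, CH3 on C3, C6 = stereocentre); C7(CH3)=C8; C9H2; C10/C11 = epoxide (CH3 on C11); C12H2, C13H2; C14 = ester carbinol; C15 = C(CH3)2OH. The target is (6R,7E,10S,11S,14S).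

Assumption: borate 4, both antipodes of the imidazolidinone catalyst and the L-series (ent) Shi ketone are bought as reagents/catalysts.

## Route

Step 1
Reactants: 1 hex-5-en-2-one; 2 (2E)-but-2-enal
Product: 3 (2E)-6-oxohept-2-enal
Conditions: second-generation Hoveyda–Grubbs catalyst (2 mol%), 2 (5 equiv), CH2Cl2, 40 °C
Reagents that add atoms: none
Why: Olefin cross-metathesis of a terminal alkene with crotonaldehyde gives the conjugated (E)-enal under thermodynamic control, with propene as the only by-product.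

Step 2
Reactants: 3 (2E)-6-oxohept-2-enal; 4 potassium (Z)-but-2-en-2-yltrifluoroborate
Product: 7 (5R)-5-[(2E)-but-2-en-2-yl]-2-methylcyclopent-1-ene-1-carbaldehyde, via keto-aldehyde 5 (not isolated), via aldol 6 (not isolated)
Conditions: (2R,5R)-5-benzyl-2-tert-butyl-3-methylimidazolidin-4-one·HCl (20 mol%), HF (48% aq, 1 equiv), DME, −20 °C; then Bn2NH·CF3CO2H (30 mol%), 40 °C
Reagents that add atoms: none
Why: Proposed new method: the imidazolidinone turns 3 into an (E)-iminium ion whose β-carbon is attacked by the boron-bearing carbon of 4 (ipso substitution of the alkenylborate, the developing β-cation being stabilised by the C–B bond, so the alkene geometry of 4 is retained and BF3 is removed by HF as KBF4), the benzyl group of the (2R,5R)-catalyst blocks one face so that the 3S adduct 5 results (the (2S,5S) antipode is known to deliver carbon nucleophiles to the opposite face of (E)-enals), and the dibenzylammonium enamine of 5 then adds to the methyl ketone (5-exo aldol) and dehydrates to the tetrasubstituted enal without touching the new stereocentre; the closest known reactions are the iminium-catalysed conjugate addition of styryl- and heteroaryl-trifluoroborates to enals and the amine-salt aldol cyclodehydration of 1,6-keto-aldehydes, and the new elements are the purely alkyl-substituted 1-methylalkenyl borate as nucleophile and its coupling to the ring closure in one flask.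

Step 3
Reactants: 7 (5R)-5-[(2E)-but-2-en-2-yl]-2-methylcyclopent-1-ene-1-carbaldehyde
Product: 8 [(5R)-5-[(2E)-but-2-en-2-yl]-2-methylcyclopent-1-en-1-yl]methanol
Conditions: NaBH4, MeOH, 0 °C
Reagents that add atoms: none
Why: Chemoselective 1,2-hydride reduction of the hindered β,β-disubstituted enal; the ring stereocentre is not enolisable and is untouched.

Step 4
Reactants: 8 [(5R)-5-[(2E)-but-2-en-2-yl]-2-methylcyclopent-1-en-1-yl]methanol
Product: 9 [(5R)-5-[(2E)-but-2-en-2-yl]-2-methylcyclopent-1-en-1-yl]methyl methyl carbonate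
Conditions: ClCO2Me, pyridine, CH2Cl2, 0 °C
Reagents that add atoms: methyl chloroformate, COC(=O)Cl
Why: O-acylation of the primary allylic alcohol installs the carbonate leaving group needed later for π-allylpalladium formation.

Step 5
Reactants: 10 geranyl acetate [(2E)-3,7-dimethylocta-2,6-dien-1-yl acetate]
Product: 12 (2E,6S)-6,7-dihydroxy-3,7-dimethyloct-2-en-1-yl acetate, via epoxide 11 (not isolated)
Conditions: ent-Shi ketone (1,2:4,5-di-O-isopropylidene-β-L-erythro-2,3-hexodiulo-2,6-pyranose, 30 mol%), KHSO5 (as 2KHSO5·KHSO4·K2SO4), K2CO3, Bu4NHSO4, Na2B4O7 buffer, MeCN/DMM, 0 °C; then Na2S2O3; then HClO4 (aq, pH 1), THF, 0 → 23 °C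
Reagents that add atoms: potassium peroxymonosulfate, [K+].[O-]S(=O)(=O)OO; water, O
Why: Shi epoxidation, in which the chiral dioxirane oxidises only the electron-rich distal trisubstituted alkene (the allylic acetate deactivates the other) through a spiro transition state, the L-series ketone giving the S epoxide, after which acid-catalysed hydrolysis opens the epoxide at the tertiary carbon so the C–O bond at the stereocentre is kept.

Step 6
Reactants: 12 (2E,6S)-6,7-dihydroxy-3,7-dimethyloct-2-en-1-yl acetate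
Product: 13 (3S,6E)-2,6-dimethyldeca-6,9-diene-2,3-diol
Conditions: tributyl(vinyl)stannane, Pd2(dba)3 (3 mol%), LiCl, DMF, 23 °C
Reagents that add atoms: tributyl(vinyl)stannane, C=C[Sn](CCCC)(CCCC)CCCC
Why: Stille allyl–vinyl coupling, in which zerovalent palladium ionises the allylic acetate and the vinyl group is delivered to the unhindered primary terminus of the π-allyl complex with retention of the E alkene, the base-free conditions keeping the free diol from attacking the π-allyl intermediate.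

Step 7
Reactants: 14 3-bromo-4-hydroxybenzoic acid
Product: 16 3-bromo-4-[(triisopropylsilyl)oxy]benzoic acid, via bis-silyl compound 15 (not isolated)
Conditions: iPr3SiCl (2.3 equiv), imidazole, DMF, 23 °C; then THF/H2O/AcOH, 23 °C
Reagents that add atoms: triisopropylsilyl chloride, CC(C)[Si](Cl)(C(C)C)C(C)C
Why: Silylation of phenol and acid followed by selective hydrolysis of the labile silyl ester leaves the robust aryl silyl ether.

Step 8
Reactants: 13 (3S,6E)-2,6-dimethyldeca-6,9-diene-2,3-diol; 16 3-bromo-4-[(triisopropylsilyl)oxy]benzoic acid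
Product: 17 (3S,6E)-2-hydroxy-2,6-dimethyldeca-6,9-dien-3-yl 3-bromo-4-[(triisopropylsilyl)oxy]benzoate
Conditions: 2-methyl-6-nitrobenzoic anhydride, Et3N, DMAP, CH2Cl2, 23 °C
Reagents that add atoms: none
Why: Shiina esterification (mixed-anhydride activation with DMAP acyl transfer) acylates the secondary hydroxyl selectively over the tertiary one and leaves the carbinol configuration unchanged.

Step 9
Reactants: 17 (3S,6E)-2-hydroxy-2,6-dimethyldeca-6,9-dien-3-yl 3-bromo-4-[(triisopropylsilyl)oxy]benzoate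
Product: 18 (3S)-2-hydroxy-2-methyl-5-[(2S,3S)-2-methyl-3-(prop-2-en-1-yl)oxiran-2-yl]pentan-3-yl 3-bromo-4-[(triisopropylsilyl)oxy]benzoate
Conditions: ent-Shi ketone (40 mol%), KHSO5 (as 2KHSO5·KHSO4·K2SO4), K2CO3, Bu4NHSO4, Na2B4O7 buffer, MeCN/DMM, 0 °C
Reagents that add atoms: potassium peroxymonosulfate, [K+].[O-]S(=O)(=O)OO
Why: Second Shi epoxidation, in which the only electron-rich alkene left is the trisubstituted one (the monosubstituted vinyl group is inert), the L-series ketone sets the (2S,3S)-epoxide under catalyst control, and the already acylated neighbouring oxygen cannot cyclise onto the epoxide.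

Step 10
Reactants: 18 (3S)-2-hydroxy-2-methyl-5-[(2S,3S)-2-methyl-3-(prop-2-en-1-yl)oxiran-2-yl]pentan-3-yl 3-bromo-4-[(triisopropylsilyl)oxy]benzoate; 9 [(5R)-5-[(2E)-but-2-en-2-yl]-2-methylcyclopent-1-en-1-yl]methyl methyl carbonate
Product: 20 (3S)-2-hydroxy-2-methyl-5-[(2S,3S)-2-methyl-3-(prop-2-en-1-yl)oxiran-2-yl]pentan-3-yl 3-{[(5R)-5-[(2E)-but-2-en-2-yl]-2-methylcyclopent-1-en-1-yl]methyl}-4-[(triisopropylsilyl)oxy]benzoate, via boronate 19 (not isolated)
Conditions: B2pin2, Pd(dppf)Cl2 (5 mol%), KOAc, dioxane, 85 °C; then 9, K3PO4 (aq), 60 °C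
Reagents that add atoms: none
Why: Miyaura borylation of the aryl bromide followed in the same flask by Suzuki–Miyaura allyl–aryl coupling, in which the π-allylpalladium complex from 9 undergoes reductive elimination at its unhindered CH2 terminus so that the tetrasubstituted ring alkene and the ring stereocentre stay as they are.

Step 11
Reactants: 20 (3S)-2-hydroxy-2-methyl-5-[(2S,3S)-2-methyl-3-(prop-2-en-1-yl)oxiran-2-yl]pentan-3-yl 3-{[(5R)-5-[(2E)-but-2-en-2-yl]-2-methylcyclopent-1-en-1-yl]methyl}-4-[(triisopropylsilyl)oxy]benzoate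
Product: 23 (6R,7E,10S,11S,14S)-macrolactone O-triisopropylsilyl ether (target skeleton with the phenol silylated), via borate 21 (not isolated), via macrocyclic borate 22 (not isolated)
Conditions: HBpin (1.5 equiv), C6H6, 40 °C; then Mo(NC6F5)(CHCMe2Ph)(NC4H2Me2-2,5)(OC6H3-2,6-(C6H2-2,4,6-iPr3)2) (10 mol%), C6H6 (1 mM), 40 °C, 100 torr; then MeOH/H2O
Reagents that add atoms: none
Why: Stereoretentive macrocyclic ring-closing metathesis, in which the tertiary hydroxyl is first masked in the flask as its pinacol borate, the molybdenum monoaryloxide pyrrolide alkylidene is loaded at the terminal vinyl group and closes onto the methyl-capped (E)-trisubstituted alkene through a metallacyclobutane where the incoming chain takes the place of the departing cap methyl, so the E geometry fixed by reagent 4 is kept and propene is lost.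

Step 12
Reactants: 23 (6R,7E,10S,11S,14S)-macrolactone O-triisopropylsilyl ether
Product: 24 CNP0346590.2, the (6R,7E,10S,11S,14S)-macrolactone with free phenol
Conditions: TBAF, AcOH, THF, 0 °C
Reagents that add atoms: none
Why: Fluoride-mediated cleavage of the aryl silyl ether under acetic acid buffering leaves the lactone, epoxide, tertiary alcohol and alkenes untouched.

## Compound list

1 | hex-5-en-2-one | CC(=O)CCC=C | starting material
2 | (2E)-but-2-enal | C/C=C/C=O | starting material
3 | (2E)-6-oxohept-2-enal | CC(=O)CC/C=C/C=O | intermediate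
4 | potassium (Z)-but-2-en-2-yltrifluoroborate | C/C=C(\C)[B-](F)(F)F.[K+] | starting material
5 | (3S)-3-[(2E)-but-2-en-2-yl]-6-oxoheptanal | C/C=C(\C)[C@H](CC=O)CCC(C)=O | intermediate
6 | (5S)-5-[(2E)-but-2-en-2-yl]-2-hydroxy-2-methylcyclopentane-1-carbaldehyde (mixture at C1 and C2) | C/C=C(\C)[C@H]1CCC(C)(O)C1C=O | intermediate
7 | (5R)-5-[(2E)-but-2-en-2-yl]-2-methylcyclopent-1-ene-1-carbaldehyde | C/C=C(\C)[C@H]1CCC(C)=C1C=O | intermediate
8 | [(5R)-5-[(2E)-but-2-en-2-yl]-2-methylcyclopent-1-en-1-yl]methanol | C/C=C(\C)[C@H]1CCC(C)=C1CO | intermediate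
9 | [(5R)-5-[(2E)-but-2-en-2-yl]-2-methylcyclopent-1-en-1-yl]methyl methyl carbonate | C/C=C(\C)[C@H]1CCC(C)=C1COC(=O)OC | intermediate
10 | geranyl acetate, (2E)-3,7-dimethylocta-2,6-dien-1-yl acetate | CC(=O)OC/C=C(C)/CCC=C(C)C | starting material
11 | (2E)-5-[(2S)-3,3-dimethyloxiran-2-yl]-3-methylpent-2-en-1-yl acetate | CC(=O)OC/C=C(C)/CC[C@@H]1OC1(C)C | intermediate
12 | (2E,6S)-6,7-dihydroxy-3,7-dimethyloct-2-en-1-yl acetate | CC(=O)OC/C=C(C)/CC[C@H](O)C(C)(C)O | intermediate
13 | (3S,6E)-2,6-dimethyldeca-6,9-diene-2,3-diol | C=CC/C=C(C)/CC[C@H](O)C(C)(C)O | intermediate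
14 | 3-bromo-4-hydroxybenzoic acid | OC(=O)c1ccc(O)c(Br)c1 | starting material
15 | triisopropylsilyl 3-bromo-4-[(triisopropylsilyl)oxy]benzoate | CC(C)[Si](OC(=O)c1ccc(O[Si](C(C)C)(C(C)C)C(C)C)c(Br)c1)(C(C)C)C(C)C | intermediate
16 | 3-bromo-4-[(triisopropylsilyl)oxy]benzoic acid | OC(=O)c1ccc(O[Si](C(C)C)(C(C)C)C(C)C)c(Br)c1 | intermediate
17 | (3S,6E)-2-hydroxy-2,6-dimethyldeca-6,9-dien-3-yl 3-bromo-4-[(triisopropylsilyl)oxy]benzoate | C=CC/C=C(C)/CC[C@H](OC(=O)c1ccc(O[Si](C(C)C)(C(C)C)C(C)C)c(Br)c1)C(C)(C)O | intermediate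
18 | (3S)-2-hydroxy-2-methyl-5-[(2S,3S)-2-methyl-3-(prop-2-en-1-yl)oxiran-2-yl]pentan-3-yl 3-bromo-4-[(triisopropylsilyl)oxy]benzoate | CC(C)[Si](Oc1ccc(cc1Br)C(=O)O[C@H](C(C)(C)O)CC[C@]2(C)O[C@H]2CC=C)(C(C)C)C(C)C | intermediate
19 | the ester 18 with 4,4,5,5-tetramethyl-1,3,2-dioxaborolan-2-yl in place of bromine | CC(C)[Si](Oc1ccc(cc1B2OC(C)(C)C(C)(C)O2)C(=O)O[C@H](C(C)(C)O)CC[C@]3(C)O[C@H]3CC=C)(C(C)C)C(C)C | intermediate
20 | (3S)-2-hydroxy-2-methyl-5-[(2S,3S)-2-methyl-3-(prop-2-en-1-yl)oxiran-2-yl]pentan-3-yl 3-{[(5R)-5-[(2E)-but-2-en-2-yl]-2-methylcyclopent-1-en-1-yl]methyl}-4-[(triisopropylsilyl)oxy]benzoate | C/C=C(\C)[C@H]1CCC(C)=C1Cc2cc(ccc2O[Si](C(C)C)(C(C)C)C(C)C)C(=O)O[C@H](C(C)(C)O)CC[C@]3(C)O[C@H]3CC=C | intermediate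
21 | 20 with the tertiary hydroxyl as its (4,4,5,5-tetramethyl-1,3,2-dioxaborolan-2-yl) borate | C/C=C(\C)[C@H]1CCC(C)=C1Cc2cc(ccc2O[Si](C(C)C)(C(C)C)C(C)C)C(=O)O[C@H](C(C)(C)OB4OC(C)(C)C(C)(C)O4)CC[C@]3(C)O[C@H]3CC=C | intermediate
22 | (6R,7E,10S,11S,14S)-macrolactone with phenol as triisopropylsilyl ether and the C15 hydroxyl as pinacol borate | CC1=C2Cc3cc(ccc3O[Si](C(C)C)(C(C)C)C(C)C)C(=O)O[C@H](C(C)(C)OB4OC(C)(C)C(C)(C)O4)CC[C@]3(C)O[C@H]3C/C=C(\C)[C@H]2CC1 | intermediate
23 | (6R,7E,10S,11S,14S)-macrolactone with phenol as triisopropylsilyl ether and free C15 hydroxyl | CC1=C2Cc3cc(ccc3O[Si](C(C)C)(C(C)C)C(C)C)C(=O)O[C@H](C(C)(C)O)CC[C@]3(C)O[C@H]3C/C=C(\C)[C@H]2CC1 | intermediate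
24 | CNP0346590.2: 16-membered lactone of 4-hydroxybenzoic acid with O14; aryl C3 carries C1H2 bonded to C2 of a cyclopentene (C2=C3, CH3 on C3, C6H); C6 carries C7(CH3)=C8H–C9H2–(10,11-trans-epoxide, CH3 on C11)–C12H2–C13H2–C14H(O-acyl)–C15(CH3)2OH; (6R,7E,10S,11S,14S) | CC1=C2Cc3cc(ccc3O)C(=O)O[C@H](C(C)(C)O)CC[C@]3(C)O[C@H]3C/C=C(\C)[C@H]2CC1 | target

## Step count and risks

Total steps: 12. Longest linear sequence: 7 steps (10 → 12 → 13 → 17 → 18 → 20 → 23 → 24; the branch from 1 is also 7).

Three steps most likely to fail: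

1. Step 2 (the proposed cascade). The aliphatic 1-methylalkenyl borate may be too weak a nucleophile for the iminium ion or may react through its unsubstituted alkene carbon instead of ipso, and the methyl ketone of 3 may interfere. Fallback with known chemistry, setting out from 1 and coming back at 5 (and so at 7 through the second stage of step 2): cross-metathesis of 1 with methyl acrylate (second-generation Hoveyda–Grubbs catalyst) gives methyl (2E)-6-oxohept-2-enoate F1. Hayashi–Miyaura 1,4-addition of commercial (Z)-but-2-en-2-ylboronic acid with Rh(acac)(C2H4)2 and (R)-BINAP (the antipode expected to give 3S; the other is used if the sense proves opposite) in dioxane/H2O gives methyl (3S)-3-[(2E)-but-2-en-2-yl]-6-oxoheptanoate F2. Reduction of ester and ketone with iBu2AlH gives (3S)-3-[(2E)-but-2-en-2-yl]heptane-1,6-diol F3, and Swern oxidation of both hydroxyls returns keto-aldehyde 5, which Bn2NH·CF3CO2H converts into 7.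

2. Step 11 (stereoretentive macrocyclic metathesis). The molybdenum alkylidene may be degraded by the epoxide or the borate-masked hydroxyl, or the ring closure onto the hindered trisubstituted alkene may be too slow at high dilution. Fallback that moves to a tolerant ruthenium carbene and a 1,1-disubstituted alkene partner, setting out from 3 and coming back at 23: run step 2 with potassium isopropenyltrifluoroborate to obtain, through (3S)-6-oxo-3-(prop-1-en-2-yl)heptanal F7 and (5S)-2-hydroxy-2-methyl-5-(prop-1-en-2-yl)cyclopentane-1-carbaldehyde F8, the enal (5R)-2-methyl-5-(prop-1-en-2-yl)cyclopent-1-ene-1-carbaldehyde F9. Reduce it as in step 3 to [(5R)-2-methyl-5-(prop-1-en-2-yl)cyclopent-1-en-1-yl]methanol F10 and acylate as in step 4 to methyl [(5R)-2-methyl-5-(prop-1-en-2-yl)cyclopent-1-en-1-yl]methyl carbonate F11. Couple F11 with boronate 19 as in step 10 to give (3S)-2-hydroxy-2-methyl-5-[(2S,3S)-2-methyl-3-(prop-2-en-1-yl)oxiran-2-yl]pentan-3-yl 3-{[(5R)-2-methyl-5-(prop-1-en-2-yl)cyclopent-1-en-1-yl]methyl}-4-[(triisopropylsilyl)oxy]benzoate F12. Close the ring with the second-generation Hoveyda–Grubbs catalyst (toluene, 80 °C, 1 mM, no hydroxyl masking needed) to 23. Here the E alkene is favoured only because C9 avoids the branched ring carbon, so any Z isomer must be separated.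

3. Step 10 (one-pot borylation and allyl–aryl coupling on the functionalised ester). The ortho-silyloxy arylboronate is hindered and may protodeboronate, the crowded π-allyl complex may undergo β-hydride elimination, and the allyl epoxide is exposed to palladium at 85 °C. Fallback that forges the aryl–CH2 bond on small partners before the epoxide-bearing alcohol is attached, setting out from 16, 9 and 13 and coming back at 20: Miyaura borylation of 16 (B2pin2, Pd(dppf)Cl2, KOAc) gives 3-(4,4,5,5-tetramethyl-1,3,2-dioxaborolan-2-yl)-4-[(triisopropylsilyl)oxy]benzoic acid F4. Suzuki–Miyaura coupling of F4 with 9 gives 3-{[(5R)-5-[(2E)-but-2-en-2-yl]-2-methylcyclopent-1-en-1-yl]methyl}-4-[(triisopropylsilyl)oxy]benzoic acid F5. Separately, Shi epoxidation of 13 with the ent-Shi ketone gives (3S)-2-methyl-5-[(2S,3S)-2-methyl-3-(prop-2-en-1-yl)oxiran-2-yl]pentane-2,3-diol F6 (kept under basic conditions to avoid cyclisation to a tetrahydrofuran). Shiina esterification of F5 with F6 at the secondary hydroxyl gives 20.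

Further compounds
F1 | step 2 | methyl (2E)-6-oxohept-2-enoate | COC(=O)/C=C/CCC(C)=O
F2 | step 2 | methyl (3S)-3-[(2E)-but-2-en-2-yl]-6-oxoheptanoate | C/C=C(\C)[C@H](CC(=O)OC)CCC(C)=O
F3 | step 2 | (3S)-3-[(2E)-but-2-en-2-yl]heptane-1,6-diol | C/C=C(\C)[C@H](CCO)CCC(C)O
F4 | step 10 | 3-(4,4,5,5-tetramethyl-1,3,2-dioxaborolan-2-yl)-4-[(triisopropylsilyl)oxy]benzoic acid | OC(=O)c1ccc(O[Si](C(C)C)(C(C)C)C(C)C)c(c1)B2OC(C)(C)C(C)(C)O2
F5 | step 10 | 3-{[(5R)-5-[(2E)-but-2-en-2-yl]-2-methylcyclopent-1-en-1-yl]methyl}-4-[(triisopropylsilyl)oxy]benzoic acid | C/C=C(\C)[C@H]1CCC(C)=C1Cc2cc(ccc2O[Si](C(C)C)(C(C)C)C(C)C)C(=O)O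
F6 | step 10 | (3S)-2-methyl-5-[(2S,3S)-2-methyl-3-(prop-2-en-1-yl)oxiran-2-yl]pentane-2,3-diol | O[C@H](C(C)(C)O)CC[C@]1(C)O[C@H]1CC=C
F7 | step 11 | (3S)-6-oxo-3-(prop-1-en-2-yl)heptanal | CC(=C)[C@H](CC=O)CCC(C)=O
F8 | step 11 | (5S)-2-hydroxy-2-methyl-5-(prop-1-en-2-yl)cyclopentane-1-carbaldehyde | CC(=C)[C@H]1CCC(C)(O)C1C=O
F9 | step 11 | (5R)-2-methyl-5-(prop-1-en-2-yl)cyclopent-1-ene-1-carbaldehyde | CC(=C)[C@H]1CCC(C)=C1C=O
F10 | step 11 | [(5R)-2-methyl-5-(prop-1-en-2-yl)cyclopent-1-en-1-yl]methanol | CC(=C)[C@H]1CCC(C)=C1CO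
F11 | step 11 | methyl [(5R)-2-methyl-5-(prop-1-en-2-yl)cyclopent-1-en-1-yl]methyl carbonate | CC(=C)[C@H]1CCC(C)=C1COC(=O)OC
F12 | step 11 | (3S)-2-hydroxy-2-methyl-5-[(2S,3S)-2-methyl-3-(prop-2-en-1-yl)oxiran-2-yl]pentan-3-yl 3-{[(5R)-2-methyl-5-(prop-1-en-2-yl)cyclopent-1-en-1-yl]methyl}-4-[(triisopropylsilyl)oxy]benzoate | CC(=C)[C@H]1CCC(C)=C1Cc2cc(ccc2O[Si](C(C)C)(C(C)C)C(C)C)C(=O)O[C@H](C(C)(C)O)CC[C@]3(C)O[C@H]3CC=C
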